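**Retrosynthetic overview** (atoms carry flavan numbers: O1, C2, C3, C4, C4a, C8a)
1. The stilbene C=C is disconnected by Horner–Wadsworth–Emmons olefination at an ortho-formyl group on the C4 aryl ring; until then that formyl carbon is held as a lactol with O-3.
2. The pyran ring O1–C2–C3–C4–C4a–C8a comes from the five-membered ring O1–C3–C4–C4a–C8a of a trans-2,3-dihydrobenzofuran that carries C2 as an exocyclic benzylic carbinol: O1 shifts from C3 to C2 while the formyl-derived oxygen closes onto C3.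
3. Enabling feature: ring oxygen O1 is vicinal to carbinol carbon C2, which its 4-benzyloxyphenyl group allows to ionise; the formyl carbon on the C4 aryl ring lets its oxygen reach C3 through a six-membered ring, anti to the C3–O1 bond.
4. The dihydrobenzofuran is built from three benzenoid pieces: aryllithium plus salicylaldehyde carbonate (C4–aryl bond), asymmetric [4+1] annulation of the derived o-quinone methide with a phenacyl sulfonium ylide (C3–C4 and O1–C3 bonds), then chelation-controlled ketone reduction.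
5. Ring order: dihydrofuran (step 6), pyran plus temporary lactol ring (step 8), lactol opened in step 10; global debenzylation ends the route.

Key step: step 8

Assumption: the chiral bis-urea catalyst of step 6 is taken in the enantiomeric form that gives (2R,3S)-14; the trans relative configuration does not depend on this choice.

**Step 1**
Reactants: 1 3,5-bis(benzyloxy)benzaldehyde
Product: 2 3,5-bis(benzyloxy)-2-bromobenzaldehyde
Conditions: NBS, MeCN, 0 °C to rt
Reagents that add atoms: N-bromosuccinimide, O=C1CCC(=O)N1Br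
Why: electrophilic aromatic bromination should go to C2, which is para to one benzyloxy group and ortho to the other, as known for 3,5-dialkoxybenzaldehydes; the position between the two ethers is more hindered.

**Step 2**
Reactants: 2 3,5-bis(benzyloxy)-2-bromobenzaldehyde
Product: 3 1,5-bis(benzyloxy)-2-bromo-3-(dimethoxymethyl)benzene
Conditions: HC(OMe)3, TsOH·H2O (cat.), MeOH, rt
Reagents that add atoms: trimethyl orthoformate, COC(OC)OC
Why: acid-catalysed acetalisation masks the aldehyde against n-BuLi and base; the acetal later serves as the latent internal nucleophile and as the stilbene carbon.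

**Step 3**
Reactants: 4 4-(benzyloxy)-2-hydroxybenzaldehyde
Product: 5 5-(benzyloxy)-2-formylphenyl tert-butyl carbonate
Conditions: Boc2O, i-Pr2NEt, DMAP (cat.), CH2Cl2, 0 °C to rt
Reagents that add atoms: di-tert-butyl dicarbonate, CC(C)(C)OC(=O)OC(=O)OC(C)(C)C
Why: O-acylation of the phenol installs a carbonate that can later move to the benzylic oxygen and leave under base, so the o-quinone methide can be generated without acid.

**Step 4**
Reactants: 3 1,5-bis(benzyloxy)-2-bromo-3-(dimethoxymethyl)benzene; 5 5-(benzyloxy)-2-formylphenyl tert-butyl carbonate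
Product: 9 [4-(benzyloxy)-2-hydroxyphenyl][2,4-bis(benzyloxy)-6-(dimethoxymethyl)phenyl]methyl tert-butyl carbonate (racemic), via aryllithium 6 (not isolated), via lithium alkoxide 7 (not isolated), via lithium phenoxide 8 (not isolated)
Conditions: n-BuLi, THF, −78 °C; then 5, −78 °C; AcOH, −78 °C; used crude at once
Reagents that add atoms: none
Why: bromine–lithium exchange, 1,2-addition of the aryllithium to the aldehyde and O-to-O transfer of the Boc group to the new alkoxide (six-membered transition state) should give, after cold protonation, a base-labile o-quinone methide precursor; its stereocenter is racemic and is erased in step 6.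

**Step 5**
Reactants: 10 1-[4-(benzyloxy)phenyl]-2-bromoethan-1-one
Product: 11 {2-[4-(benzyloxy)phenyl]-2-oxoethyl}dimethylsulfonium bromide
Conditions: Me2S, acetone, rt
Reagents that add atoms: dimethyl sulfide, CSC
Why: SN2 alkylation of dimethyl sulfide by the α-bromoketone gives the precursor of a carbonyl-stabilised sulfonium ylide.

**Step 6**
Reactants: 9 [4-(benzyloxy)-2-hydroxyphenyl][2,4-bis(benzyloxy)-6-(dimethoxymethyl)phenyl]methyl tert-butyl carbonate; 11 {2-[4-(benzyloxy)phenyl]-2-oxoethyl}dimethylsulfonium bromide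
Product: 14 [(2R,3S)-6-(benzyloxy)-3-[2,4-bis(benzyloxy)-6-(dimethoxymethyl)phenyl]-2,3-dihydro-1-benzofuran-2-yl][4-(benzyloxy)phenyl]methanone, via sulfonium ylide 12 (not isolated), via o-quinone methide 13 (not isolated)
Conditions: Cs2CO3, chiral C2-symmetric bis-urea catalyst (10 mol %), CH2Cl2, −20 °C to rt
Reagents that add atoms: none
Why: formal [4+1] annulation of a sulfur ylide with an o-quinone methide: base releases 13 from 9 by 1,4-elimination of tert-butyl carbonate and deprotonates 11 to 12, the ylide carbon (future C3) adds to the methide carbon (future C4) and the phenoxide displaces dimethyl sulfide (5-exo-tet); the trans relation follows from the anti arrangement in the closure and from the epimerisable position next to the ketone, the absolute configuration from the hydrogen-bond catalyst bound to the quinone methide oxygen.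

**Step 7**
Reactants: 14 [(2R,3S)-6-(benzyloxy)-3-[2,4-bis(benzyloxy)-6-(dimethoxymethyl)phenyl]-2,3-dihydro-1-benzofuran-2-yl][4-(benzyloxy)phenyl]methanone
Product: 15 (S)-[(2R,3S)-6-(benzyloxy)-3-[2,4-bis(benzyloxy)-6-(dimethoxymethyl)phenyl]-2,3-dihydro-1-benzofuran-2-yl][4-(benzyloxy)phenyl]methanol
Conditions: Zn(BH4)2, Et2O, −40 to −20 °C; aq. NH4Cl
Reagents that add atoms: none
Why: Cram-chelate reduction: zinc bridges the ketone oxygen and ring oxygen O1, and hydride should enter from the carbonyl face next to H-3 and away from C4 with its aryl group, giving the (S)-carbinol, the epimer whose C2–OH bond can lie anti to C3–O1 with the aryl group on the side of H-3.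

**Step 8**
Reactants: 15 (S)-[(2R,3S)-6-(benzyloxy)-3-[2,4-bis(benzyloxy)-6-(dimethoxymethyl)phenyl]-2,3-dihydro-1-benzofuran-2-yl][4-(benzyloxy)phenyl]methanol
Product: 18 lactol of (2R,3S,4S)-7-(benzyloxy)-2-[4-(benzyloxy)phenyl]-4-[2,4-bis(benzyloxy)-6-formylphenyl]-3,4-dihydro-2H-chromen-3-ol (six-membered hemiacetal between O-3 and the formyl carbon; anomer mixture), via hydroxy aldehyde 16 (not isolated), via oxiranium ion 17 (not isolated)
Conditions: TsOH·H2O (20 mol %), HFIP–H2O (20:1), 0.01 M, 0 °C to rt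
Reagents that add atoms: water, O
Why: Proposed new method: acid unmasks the acetal to aldehyde 16 and ionises the p-benzyloxybenzylic C2–OH, the vicinal ring oxygen O1 closes onto C2 (3-exo-tet) to give oxiranium ion 17, and the oxygen of the hydrated ortho-formyl group opens 17 at C3 (6-exo-tet, anti to O1), so that O1 has moved from C3 to C2 and the ring O1–C3–C4–C4a–C8a has become O1–C2–C3–C4–C4a–C8a. The closest known reactions are the ring expansion of 2-(1-sulfonyloxyalkyl)tetrahydrofurans to tetrahydropyran-3-yl esters through bicyclic oxiranium ions and the isomerisation of 2-(halomethyl)-2,3-dihydrobenzofurans to 3-halochromans; the new elements are the benzylic dihydrobenzofuranyl carbinol and the termination by a tethered carbonyl hydrate. C3 is inverted by the backside attack, which turns the trans relation of the dihydrobenzofuran into the 3,4-trans relation of the flavan; C2 is set by inversion of the (S)-carbinol, and a free cation should converge on the same result because the oxiranium with the aryl group trans to C4 is the less strained one; C4 is untouched and the lactol carbon is uncontrolled and disappears in step 10. The step needs opening of 17 at C3 and not at benzylic C2: the tether makes C3 attack a six-membered and C2 attack a seven-membered closure, the trans-fused 6/6 lactol is strain-free whereas attack by the flanking benzyloxy oxygen would give a trans-fused 5/6 system, and capture at C2 is reversible because the 4-benzyloxyphenyl group lets that bond re-ionise while the new C3–O bond does not. Loss of the C3 proton (leading to a benzofuran) is the competing drain; low temperature, high dilution and an ionising, weakly basic medium are chosen against it.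

**Step 9**
Reactants: 19 1,2-bis(benzyloxy)-4-(chloromethyl)benzene
Product: 20 diethyl {[3,4-bis(benzyloxy)phenyl]methyl}phosphonate
Conditions: P(OEt)3, neat, 130 °C
Reagents that add atoms: triethyl phosphite, CCOP(OCC)OCC
Why: Michaelis–Arbuzov reaction of a benzylic chloride.

**Step 10**
Reactants: 18 lactol of (2R,3S,4S)-7-(benzyloxy)-2-[4-(benzyloxy)phenyl]-4-[2,4-bis(benzyloxy)-6-formylphenyl]-3,4-dihydro-2H-chromen-3-ol; 20 diethyl {[3,4-bis(benzyloxy)phenyl]methyl}phosphonate
Product: 21 (2R,3S,4S)-7-(benzyloxy)-2-[4-(benzyloxy)phenyl]-4-{2,4-bis(benzyloxy)-6-[(E)-2-[3,4-bis(benzyloxy)phenyl]ethenyl]phenyl}-3,4-dihydro-2H-chromen-3-ol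
Conditions: KOtBu (3 equiv), THF, 0 °C to rt
Reagents that add atoms: none
Why: Horner–Wadsworth–Emmons olefination: base opens the lactol to the hydroxy aldehyde, and the benzylphosphonate anion should give the (E)-stilbene, as is usual for semi-stabilised phosphonates; the temporary ring is removed and no flavan stereocenter is touched.

**Step 11**
Reactants: 21 (2R,3S,4S)-7-(benzyloxy)-2-[4-(benzyloxy)phenyl]-4-{2,4-bis(benzyloxy)-6-[(E)-2-[3,4-bis(benzyloxy)phenyl]ethenyl]phenyl}-3,4-dihydro-2H-chromen-3-ol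
Product: 22 (2R,3S,4S)-4-{2-[(E)-2-(3,4-dihydroxyphenyl)ethenyl]-4,6-dihydroxyphenyl}-2-(4-hydroxyphenyl)-3,4-dihydro-2H-chromene-3,7-diol (CNP0170061.1)
Conditions: BCl3, pentamethylbenzene, CH2Cl2, −78 °C; MeOH quench
Reagents that add atoms: none
Why: Lewis-acid cleavage of the six aryl benzyl ethers with a non-basic cation scavenger should leave the alkene, the benzylic ring ether and the three stereocenters untouched, where hydrogenolysis would reduce the stilbene.

**Compound list**
1 | 3,5-bis(benzyloxy)benzaldehyde | O=Cc1cc(OCc2ccccc2)cc(OCc2ccccc2)c1 | starting material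
2 | 3,5-bis(benzyloxy)-2-bromobenzaldehyde | O=Cc1cc(OCc2ccccc2)cc(OCc2ccccc2)c1Br | intermediate
3 | 1,5-bis(benzyloxy)-2-bromo-3-(dimethoxymethyl)benzene | COC(OC)c1cc(OCc2ccccc2)cc(OCc2ccccc2)c1Br | intermediate
4 | 4-(benzyloxy)-2-hydroxybenzaldehyde | O=Cc1ccc(OCc2ccccc2)cc1O | starting material
5 | 5-(benzyloxy)-2-formylphenyl tert-butyl carbonate | O=Cc1ccc(OCc2ccccc2)cc1OC(=O)OC(C)(C)C | intermediate
6 | [2,4-bis(benzyloxy)-6-(dimethoxymethyl)phenyl]lithium (not isolated) | COC(OC)c1cc(OCc2ccccc2)cc(OCc2ccccc2)c1[Li] | intermediate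
7 | lithium alkoxide from addition of 6 to 5, Boc still on the phenol oxygen (not isolated) | [Li]OC(c1ccc(OCc2ccccc2)cc1OC(=O)OC(C)(C)C)c1c(OCc2ccccc2)cc(OCc2ccccc2)cc1C(OC)OC | intermediate
8 | lithium phenoxide after Boc transfer to the benzylic oxygen (not isolated) | [Li]Oc1cc(OCc2ccccc2)ccc1C(OC(=O)OC(C)(C)C)c1c(OCc2ccccc2)cc(OCc2ccccc2)cc1C(OC)OC | intermediate
9 | [4-(benzyloxy)-2-hydroxyphenyl][2,4-bis(benzyloxy)-6-(dimethoxymethyl)phenyl]methyl tert-butyl carbonate (racemic) | CC(C)(C)OC(=O)OC(c1ccc(OCc2ccccc2)cc1O)c1c(OCc2ccccc2)cc(OCc2ccccc2)cc1C(OC)OC | intermediate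
10 | 1-[4-(benzyloxy)phenyl]-2-bromoethan-1-one | O=C(CBr)c1ccc(OCc2ccccc2)cc1 | starting material
11 | {2-[4-(benzyloxy)phenyl]-2-oxoethyl}dimethylsulfonium bromide | C[S+](C)CC(=O)c1ccc(OCc2ccccc2)cc1.[Br-] | intermediate
12 | dimethylsulfonium 2-[4-(benzyloxy)phenyl]-2-oxoethylide (not isolated) | C[S+](C)[CH-]C(=O)c1ccc(OCc2ccccc2)cc1 | intermediate
13 | 3-(benzyloxy)-6-{[2,4-bis(benzyloxy)-6-(dimethoxymethyl)phenyl]methylidene}cyclohexa-2,4-dien-1-one, the o-quinone methide (not isolated) | O=C1C=C(OCc2ccccc2)C=CC1=Cc1c(OCc2ccccc2)cc(OCc2ccccc2)cc1C(OC)OC | intermediate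
14 | [(2R,3S)-6-(benzyloxy)-3-[2,4-bis(benzyloxy)-6-(dimethoxymethyl)phenyl]-2,3-dihydro-1-benzofuran-2-yl][4-(benzyloxy)phenyl]methanone (trans) | O=C(c1ccc(OCc2ccccc2)cc1)[C@@H]1Oc2cc(OCc3ccccc3)ccc2[C@H]1c1c(OCc2ccccc2)cc(OCc2ccccc2)cc1C(OC)OC | intermediate
15 | (S)-[(2R,3S)-6-(benzyloxy)-3-[2,4-bis(benzyloxy)-6-(dimethoxymethyl)phenyl]-2,3-dihydro-1-benzofuran-2-yl][4-(benzyloxy)phenyl]methanol | O[C@@H](c1ccc(OCc2ccccc2)cc1)[C@@H]1Oc2cc(OCc3ccccc3)ccc2[C@H]1c1c(OCc2ccccc2)cc(OCc2ccccc2)cc1C(OC)OC | intermediate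
16 | 3,5-bis(benzyloxy)-2-[(2R,3S)-6-(benzyloxy)-2-[(S)-[4-(benzyloxy)phenyl](hydroxy)methyl]-2,3-dihydro-1-benzofuran-3-yl]benzaldehyde (not isolated) | O[C@@H](c1ccc(OCc2ccccc2)cc1)[C@@H]1Oc2cc(OCc3ccccc3)ccc2[C@H]1c1c(OCc2ccccc2)cc(OCc2ccccc2)cc1C=O | intermediate
17 | oxiranium ion: O1 bridges C2 and C3 of the dihydrobenzofuran; 4-benzyloxyphenyl on C2 trans to C4 across the three-membered ring (not isolated) | O(Cc1ccccc1)c1ccc(cc1)[C@H]1[O+]2c3cc(OCc4ccccc4)ccc3[C@@H](c3c(OCc4ccccc4)cc(OCc4ccccc4)cc3C=O)[C@H]12 | intermediate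
18 | lactol of (2R,3S,4S)-7-(benzyloxy)-2-[4-(benzyloxy)phenyl]-4-[2,4-bis(benzyloxy)-6-formylphenyl]-3,4-dihydro-2H-chromen-3-ol: six-membered hemiacetal between O-3 and the formyl carbon, trans-fused to the pyran ring, anomer mixture | O(Cc1ccccc1)c1ccc(cc1)[C@H]1Oc2cc(OCc5ccccc5)ccc2[C@H]3c4c(OCc5ccccc5)cc(OCc5ccccc5)cc4C(O)O[C@H]13 | intermediate
19 | 1,2-bis(benzyloxy)-4-(chloromethyl)benzene | ClCc1ccc(OCc2ccccc2)c(OCc2ccccc2)c1 | starting material
20 | diethyl {[3,4-bis(benzyloxy)phenyl]methyl}phosphonate | CCOP(=O)(OCC)Cc1ccc(OCc2ccccc2)c(OCc2ccccc2)c1 | intermediate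
21 | (2R,3S,4S)-7-(benzyloxy)-2-[4-(benzyloxy)phenyl]-4-{2,4-bis(benzyloxy)-6-[(E)-2-[3,4-bis(benzyloxy)phenyl]ethenyl]phenyl}-3,4-dihydro-2H-chromen-3-ol | O(Cc1ccccc1)c1ccc(cc1)[C@H]1Oc2cc(OCc5ccccc5)ccc2[C@@H](c2c(OCc5ccccc5)cc(OCc5ccccc5)cc2/C=C/c2ccc(OCc5ccccc5)c(OCc5ccccc5)c2)[C@@H]1O | intermediate
22 | (2R,3S,4S)-4-{2-[(E)-2-(3,4-dihydroxyphenyl)ethenyl]-4,6-dihydroxyphenyl}-2-(4-hydroxyphenyl)-3,4-dihydro-2H-chromene-3,7-diol (CNP0170061.1) | Oc1ccc([C@H]2Oc3cc(O)ccc3[C@@H](c3c(O)cc(O)cc3/C=C/c3ccc(O)c(O)c3)[C@@H]2O)cc1 | target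

**Step count**
Total: 11 steps. Longest linear sequence: 8 steps (1, 2, 4, 6, 7, 8, 10, 11).

**Steps most likely to fail**

Step 8 (proposed new method). What may go wrong: the benzylic cation may lose the C3 proton and aromatise to a 2-benzylbenzofuran, or be captured only at the benzylic carbon, before the 1,2-oxygen shift and the closure onto C3 take place. The fallback uses known chemistry, gives up the oxygen shift and sets out from ketone 14. Samarium diiodide (THF–MeOH, −78 °C) should cleave the α-aryloxy C–O bond and give the phenolic ketone F1 with C4 intact. Cyclodehydration (PPTS, HC(OMe)3, toluene, 80 °C) should give the 4H-chromene F2. Hydroboration–oxidation (BH3·SMe2, THF, 0 °C; then NaOH, H2O2) should add boron to C3 anti to the C4 aryl group and hydrogen to C2 on the same face, giving the all-trans flavan-3-ol acetal F3. Mild acetal hydrolysis (PPTS, acetone–H2O) then returns to the route at lactol 18.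

Step 6. What may go wrong: poor facial discrimination by the hydrogen-bond catalyst, or slow conjugate addition at the methide carbon flanked by a 2,6-disubstituted aryl group, leaving the o-quinone methide to oligomerise. The fallback sets out from 9 and sets C4 by a different bond construction. The o-quinone methide released from 9 should add diethyl (E)-[2-(4-benzyloxyphenyl)ethenyl]boronate under catalysis by a 3,3′-dibromo-BINOL of the appropriate hand, giving the allyl phenol F4. Reagent-controlled Shi epoxidation (ent-Shi ketone, Oxone, pH 10.5) should give the epoxy phenol F5, whose phenoxide closes 5-exo-tet at C3 with inversion under the basic conditions. This comes back to the route at carbinol 15 without the ketone stage.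

Step 11. What may go wrong: Lewis-acid ionisation of the benzylic C2–O1 bond with loss of configuration at C2, or acid addition across the electron-rich stilbene while six benzyl ethers are cleaved. The fallback removes the benzyl groups before the alkene exists and sets out from lactol 18. Hydrogenolysis (H2, Pd/C, EtOAc–THF, stopped before the lactol is reduced) should give the tetraphenol lactol F6, and silylation (TBSCl, imidazole, DMF) the tetrakis-silyl ether F7. Phosphonate 20 is hydrogenolysed to the catechol phosphonate F8 and silylated to the bis-silyl phosphonate F9. Horner–Wadsworth–Emmons reaction of F7 with F9 (KHMDS, THF, −78 to 0 °C) should give the hexakis-silyl ether F10, and HF·pyridine in THF returns to the route at target 22.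

**Further compounds**
F1 | step 8 | (3S)-3-[4-(benzyloxy)-2-hydroxyphenyl]-1-[4-(benzyloxy)phenyl]-3-[2,4-bis(benzyloxy)-6-(dimethoxymethyl)phenyl]propan-1-one | O=C(c1ccc(OCc2ccccc2)cc1)C[C@@H](c1ccc(OCc2ccccc2)cc1O)c1c(OCc2ccccc2)cc(OCc2ccccc2)cc1C(OC)OC
F2 | step 8 | (4S)-7-(benzyloxy)-2-[4-(benzyloxy)phenyl]-4-[2,4-bis(benzyloxy)-6-(dimethoxymethyl)phenyl]-4H-chromene | O(Cc1ccccc1)c1ccc(cc1)C1=C[C@H](c2c(OCc3ccccc3)cc(OCc3ccccc3)cc2C(OC)OC)c2ccc(OCc3ccccc3)cc2O1
F3 | step 8 | (2R,3S,4S)-7-(benzyloxy)-2-[4-(benzyloxy)phenyl]-4-[2,4-bis(benzyloxy)-6-(dimethoxymethyl)phenyl]-3,4-dihydro-2H-chromen-3-ol | O(Cc1ccccc1)c1ccc(cc1)[C@H]1Oc2cc(OCc3ccccc3)ccc2[C@@H](c2c(OCc3ccccc3)cc(OCc3ccccc3)cc2C(OC)OC)[C@@H]1O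
F4 | step 6 | 5-(benzyloxy)-2-[(1S,2E)-3-[4-(benzyloxy)phenyl]-1-[2,4-bis(benzyloxy)-6-(dimethoxymethyl)phenyl]prop-2-en-1-yl]phenol | Oc1cc(OCc2ccccc2)ccc1[C@H](/C=C/c1ccc(OCc2ccccc2)cc1)c1c(OCc2ccccc2)cc(OCc2ccccc2)cc1C(OC)OC
F5 | step 6 | 5-(benzyloxy)-2-[(S)-[(2S,3S)-3-[4-(benzyloxy)phenyl]oxiran-2-yl][2,4-bis(benzyloxy)-6-(dimethoxymethyl)phenyl]methyl]phenol | Oc1cc(OCc2ccccc2)ccc1[C@H]([C@@H]1O[C@H]1c1ccc(OCc2ccccc2)cc1)c1c(OCc2ccccc2)cc(OCc2ccccc2)cc1C(OC)OC
F6 | step 11 | lactol of (2R,3S,4S)-4-(2-formyl-4,6-dihydroxyphenyl)-2-(4-hydroxyphenyl)-3,4-dihydro-2H-chromene-3,7-diol (hemiacetal between O-3 and the formyl carbon) | Oc1ccc(cc1)[C@H]1Oc2cc(O)ccc2[C@H]3c4c(O)cc(O)cc4C(O)O[C@H]13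
F7 | step 11 | tetrakis(tert-butyldimethylsilyl) ether of F6 at the four phenolic oxygens | CC(C)(C)[Si](C)(C)Oc1ccc(cc1)[C@H]1Oc2cc(O[Si](C)(C)C(C)(C)C)ccc2[C@H]3c4c(O[Si](C)(C)C(C)(C)C)cc(O[Si](C)(C)C(C)(C)C)cc4C(O)O[C@H]13
F8 | step 11 | diethyl [(3,4-dihydroxyphenyl)methyl]phosphonate | CCOP(=O)(OCC)Cc1ccc(O)c(O)c1
F9 | step 11 | diethyl {[3,4-bis(tert-butyldimethylsilyloxy)phenyl]methyl}phosphonate | CCOP(=O)(OCC)Cc1ccc(O[Si](C)(C)C(C)(C)C)c(O[Si](C)(C)C(C)(C)C)c1
F10 | step 11 | hexakis(tert-butyldimethylsilyl) ether of 22 at the six phenolic oxygens | CC(C)(C)[Si](C)(C)Oc1ccc(cc1)[C@H]1Oc2cc(O[Si](C)(C)C(C)(C)C)ccc2[C@@H](c2c(O[Si](C)(C)C(C)(C)C)cc(O[Si](C)(C)C(C)(C)C)cc2/C=C/c2ccc(O[Si](C)(C)C(C)(C)C)c(O[Si](C)(C)C(C)(C)C)c2)[C@@H]1O
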